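You cannot make more links than the limiting reagent allows: one first end group and one second end group give one link.

| setting | Saturday's | Thursday's | Tuesday's | dusk | noon | midnight | dawn |
|---|---|---|---|---|---|---|---|
| first end groups | 0.10 M | 0.10 M | 0.10 M | 0.10 M | 0.10 M | 0.10 M (fed, over 6.0 h) | 0.10 M (fed, over 6.0 h) |
| second end groups | 0.11 M | 0.055 M | 0.083 M | 0.110 M (fed, over 6.0 h) | 0.110 M (fed, over 1.5 h) | 0.110 M | 0.110 M |
| temperature | 95 °C | 106 °C | 95 °C | 100 °C | 100 °C |  | 100 °C |
| remark | run made earlier | run made earlier | run made earlier | all else is in the flask from the start; the feed brings no volume worth counting | all else is in the flask from the start; the feed brings no volume worth counting | the addition at 80 °C, then warmed to 100 °C; the feed brings no volume worth counting | all else is in the flask from the start; the feed brings no volume worth counting |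
| time |  |  |  | 8.0 h | 8.0 h | 8.0 h | 8.0 h |

| Saturday's: time / h | Saturday's: links / % | Thursday's: time / h | Thursday's: links / % | Tuesday's: time / h | Tuesday's: links / % |
|---|---|---|---|---|---|
| 1.33 | 43.7 | 0.833 | 29.0 | 1.50 | 36.4 |
| 2.50 | 58.0 | 2.50 | 40.8 | 3.00 | 50.0 |
| 4.00 | 66.7 | 4.00 | 41.6 | 5.00 | 58.5 |
| 5.00 | 70.6 | 6.00 | 37.3 | 6.00 | 59.7 |

(readings scatter by 0.5 percentage points)

- the flask that comes out highest in amount of links, in percent of the first end groups charged, or "all alike" when all lie within 1.5 percentage points (dusk / noon / midnight / dawn / all alike)
- links at the end, in percent of the first end groups charged, dusk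
- links at the end, in percent of the first end groups charged, noon
- links at the end, in percent of the first end groups charged, midnight
- links at the end, in percent of the first end groups charged, dawn

- the numbers in the tables scatter with a standard deviation of 0.5 percentage points

Look at Thursday's run. Its second end groups allow 55.0% of the first end groups charged. Yet the links read 41.6% after 4.00 h, below that ceiling, and then 37.3% after 6.00 h. So links must fade while they are made.

Reckon it this way. Thursday's last two readings give a fading rate of 0.0546 h⁻¹. Its first reading gives a making constant of 10.9 M⁻¹ h⁻¹. Links rise while [first end groups][second end groups]/[links], call it the index, exceeds their ratio. That ratio, 0.00503 M, is the crossing value, the index at which making equals fading. It is read at 106 °C, and I carry it unchanged.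

With near-equal charges, the index reaches that value when 20.0% of the first end groups remain. Saturday's first reading gives 5.13 M⁻¹ h⁻¹ at 95 °C. Interpolating logarithmically gives 7.21 M⁻¹ h⁻¹ at 100 °C. The crossing then takes 5.53 h, and I add half the feed time. Noon crosses at 6.28 h, inside the time. Dusk needs 8.53 h, beyond it. I back noon.

The forecast also names noon: 69% there, 67.3% for dusk, 65% for midnight, 67% for dawn. Its grounds: “the fall does not slow as a link + A loss would, so I take a first-order loss”.

The flasks give noon highest: 71.9% for noon, 69.0% for dusk, 65.3% for midnight, 63.2% for dawn.

    links ⇌ isomer of the product (K = 16.9, k = 0.0293 h⁻¹, Ea = 120 kJ mol⁻¹, ΔH = −56.0 kJ mol⁻¹)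
    first end groups + second end groups → links + by-product (k = 7.72 M⁻¹ h⁻¹, Ea = 83.0 kJ mol⁻¹)
    second end groups → decomposed reagent (k = 0.0495 h⁻¹, Ea = 121 kJ mol⁻¹)
    (constants at 100 °C)

The fading is links passing into isomer of the product. At the end, noon's index is 0.00268 M, below 0.00503 M. Dusk's is 0.00730 M, above it. Now take a neighbour of noon charged with 0.27 M of second end groups. Its end index is 3.57 × 10⁻⁵ M, far below the crossing value. Its first end groups stand at 0.0251%, and its links at 82.2%.

(Readings and results stem from a simulated flask with made-up constants; scatter was added.)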